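**Plan**
1. Retrosynthetic cuts, in order:
   - (i) the O–Si bond of a silyl-masked ring-B phenol;
   - (ii) the C1'–C(=O) bond between ring A and the enone carbonyl, traced back by a retro-photo-Fries shift to the O-2' (E)-p-coumarate of 2,4-diprenylresorcinol;
   - (iii) that ester C–O bond;
   - (iv) the two aryl–CH2 bonds of the prenyl groups, back to 4-bromoresorcinol.
2. Enabling feature: in ring A, C1' is the only hydrogen-bearing carbon that is ortho or para to an oxygen (ortho to O-2', para to O-4'). C3' and C5' are blocked by prenyl groups and C6' is meta to both oxygens. An acyl group set loose from O-2' can therefore settle only on C1', and using light instead of a Lewis acid spares the acid-sensitive ortho-prenylphenol units.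
3. Forward order: both benzene rings are bought and no ring is built. The sequence is prenyl at the C–Br carbon (Br/Li exchange), prenyl between the two acetal oxygens (directed metalation), acetal removal, esterification with silylated p-coumaric acid, light-driven O→C acyl shift, desilylation.
4. Stereochemistry: there is no stereocentre. The E double bond is bought with trans-p-coumaric acid, and the chelated E-chalcone is the thermodynamic and photostationary sink.

Key step: step 7

Assumption: the target has no stereocentre and is achiral, so "single enantiomer" is read as the single E isomer of the enone double bond.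

Step 1
Reactants: 1 4-bromoresorcinol
Product: 2 1-bromo-2,4-bis(methoxymethoxy)benzene
Conditions: NaH (2.4 equiv), MOMCl (2.4 equiv), DMF, 0 °C → rt
Reagents that add atoms: chloromethyl methyl ether (MOMCl), COCCl
Why: Williamson-type O-alkylation of both phenoxides masks the acidic OH groups as MOM acetals and installs the two oxygen-based directing groups used in steps 2 and 3.

Step 2
Reactants: 2 1-bromo-2,4-bis(methoxymethoxy)benzene
Product: 4 2,4-bis(methoxymethoxy)-1-(3-methylbut-2-en-1-yl)benzene, via aryllithium 3 (not isolated)
Conditions: n-BuLi (1.05 equiv), THF, −78 °C; CuI (10 mol %), prenyl bromide, −78 °C → rt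
Reagents that add atoms: prenyl bromide (1-bromo-3-methylbut-2-ene), CC(C)=CCBr
Why: Bromine–lithium exchange is faster at −78 °C than any deprotonation and places the carbanion exactly where the bromine stood, and copper-catalysed SN2 allylation of the chelated aryllithium by prenyl bromide should deliver the linear prenyl group.

Step 3
Reactants: 4 2,4-bis(methoxymethoxy)-1-(3-methylbut-2-en-1-yl)benzene
Product: 6 1,3-bis(methoxymethoxy)-2,4-bis(3-methylbut-2-en-1-yl)benzene, via aryllithium 5 (not isolated)
Conditions: n-BuLi (1.1 equiv), THF, 0 °C; CuI (10 mol %), prenyl bromide, −20 °C → rt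
Reagents that add atoms: prenyl bromide (1-bromo-3-methylbut-2-ene), CC(C)=CCBr
Why: Directed ortho-metalation, in which the C–H between the two OCH2OMe groups is acidified and pre-complexed from both sides and should be removed faster than the benzylic/allylic CH2 or the other ring hydrogens, followed by copper-catalysed allylation to set the second prenyl group.

Step 4
Reactants: 6 1,3-bis(methoxymethoxy)-2,4-bis(3-methylbut-2-en-1-yl)benzene
Product: 7 2,4-bis(3-methylbut-2-en-1-yl)benzene-1,3-diol (2,4-diprenylresorcinol)
Conditions: conc. HCl (cat.), MeOH, 40 °C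
Reagents that add atoms: none
Why: Acid-catalysed transacetalisation to methanol cleaves aryl MOM ethers under conditions dilute and mild enough that protonation of the trisubstituted alkenes (chroman formation) should remain slow, as is usual for MOM removal from prenylated phenols.

Step 5
Reactants: 8 (E)-4-hydroxycinnamic acid (trans-p-coumaric acid)
Product: 10 (E)-3-[4-(tert-butyldimethylsilyloxy)phenyl]prop-2-enoic acid, via bis-silyl derivative 9 (not isolated)
Conditions: TBSCl (2.3 equiv), imidazole, DMF, rt; then AcOH/THF/H2O, rt
Reagents that add atoms: tert-butyldimethylsilyl chloride (TBSCl), CC(C)(C)[Si](C)(C)Cl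
Why: Exhaustive silylation followed by selective hydrolysis of the far more labile silyl ester leaves only the phenol masked, so the acid cannot oligomerise through its own OH in step 6, and the alkene geometry is untouched.

Step 6
Reactants: 7 2,4-diprenylresorcinol; 10 (E)-3-[4-(tert-butyldimethylsilyloxy)phenyl]prop-2-enoic acid
Product: 11 3-hydroxy-2,4-bis(3-methylbut-2-en-1-yl)phenyl (E)-3-[4-(tert-butyldimethylsilyloxy)phenyl]prop-2-enoate
Conditions: DCC (1.05 equiv), DMAP (cat.), CH2Cl2, 0 °C → rt, 10 added slowly to 7
Reagents that add atoms: none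
Why: Steglich esterification, in which DMAP-mediated acyl transfer is sensitive to steric hindrance, so the OH flanked by one prenyl group and one hydrogen (the future O-2') should be acylated in preference to the OH flanked by two prenyl groups.

Step 7
Reactants: 11 3-hydroxy-2,4-bis(3-methylbut-2-en-1-yl)phenyl (E)-3-[4-(tert-butyldimethylsilyloxy)phenyl]prop-2-enoate
Product: 14 (E)-3-[4-(tert-butyldimethylsilyloxy)phenyl]-1-[2,4-dihydroxy-3,5-bis(3-methylbut-2-en-1-yl)phenyl]prop-2-en-1-one, via caged radical pair 12 (not isolated), via ortho-acyl dienone 13 (not isolated)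
Conditions: hν (medium-pressure Hg lamp, Pyrex, λ > 290 nm), Ar-sparged MeCN (ca. 3 mM), FEP flow coil, 20 °C
Reagents that add atoms: none
Why: Excitation of the aryl ester chromophore of 11 populates a dissociative state in which the O-2'–C(=O) bond breaks homolytically to the solvent-caged phenoxyl/cinnamoyl radical pair 12, which recombines at a ring carbon of high spin density to give dienone 13, and 13 enolises to the hydrogen-bonded 2'-hydroxy ketone 14. The closest known reaction type is the photo-Fries rearrangement of aryl cinnamates to 2'-hydroxychalcones. No ring is closed and no lasting stereocentre arises, since the sp3 carbon of 13 becomes planar again on enolisation. The step needs site selectivity, and ring A secures it: of the three spin-bearing carbons two (C3' and C5') carry prenyl groups, so capture there gives dienones that cannot enolise and should fall apart again, whereas C1' bears hydrogen and leads irreversibly to the phenol (an ester on the more hindered O-4' would reach the same carbon by the para shift). It also needs chemoselectivity, which the conditions supply: no acid is present to close the ortho-prenylphenol units to chromans, high dilution disfavours cinnamate [2+2] dimerisation, exclusion of O2 prevents the singlet-oxygen ene reaction of the prenyl groups, acetonitrile ties up the free OH by hydrogen bonding against phenol-to-alkene proton transfer, and the α,β-unsaturated acyl radical should not lose CO at a competitive rate. E/Z isomerisation of the cinnamate is not destructive, because both ester isomers can rearrange and the chelated E-chalcone, which sheds its excitation by excited-state proton transfer, should be the photostationary sink.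

Step 8
Reactants: 14 (E)-3-[4-(tert-butyldimethylsilyloxy)phenyl]-1-[2,4-dihydroxy-3,5-bis(3-methylbut-2-en-1-yl)phenyl]prop-2-en-1-one
Product: 15 (E)-1-[2,4-dihydroxy-3,5-bis(3-methylbut-2-en-1-yl)phenyl]-3-(4-hydroxyphenyl)prop-2-en-1-one (target)
Conditions: KHF2 (2 equiv), MeOH/THF, rt
Reagents that add atoms: none
Why: Fluoride-induced Si–O cleavage by the weakly acidic bifluoride is selective for aryl silyl ethers and avoids both base (chalcone-to-flavanone cyclisation) and strong acid (chroman formation).

**Compound list**
1 | 4-bromoresorcinol (4-bromobenzene-1,3-diol) | Oc1ccc(Br)c(O)c1 | starting material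
2 | 1-bromo-2,4-bis(methoxymethoxy)benzene | COCOc1ccc(Br)c(OCOC)c1 | intermediate
3 | [2,4-bis(methoxymethoxy)phenyl]lithium | [Li]c1ccc(OCOC)cc1OCOC | intermediate
4 | 2,4-bis(methoxymethoxy)-1-(3-methylbut-2-en-1-yl)benzene | CC(C)=CCc1ccc(OCOC)cc1OCOC | intermediate
5 | [2,6-bis(methoxymethoxy)-3-(3-methylbut-2-en-1-yl)phenyl]lithium | CC(C)=CCc1ccc(OCOC)c([Li])c1OCOC | intermediate
6 | 1,3-bis(methoxymethoxy)-2,4-bis(3-methylbut-2-en-1-yl)benzene | CC(C)=CCc1ccc(OCOC)c(CC=C(C)C)c1OCOC | intermediate
7 | 2,4-bis(3-methylbut-2-en-1-yl)benzene-1,3-diol (2,4-diprenylresorcinol) | CC(C)=CCc1ccc(O)c(CC=C(C)C)c1O | intermediate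
8 | (E)-4-hydroxycinnamic acid (trans-p-coumaric acid) | OC(=O)/C=C/c1ccc(O)cc1 | starting material
9 | tert-butyldimethylsilyl (E)-3-[4-(tert-butyldimethylsilyloxy)phenyl]prop-2-enoate | CC(C)(C)[Si](C)(C)OC(=O)/C=C/c1ccc(O[Si](C)(C)C(C)(C)C)cc1 | intermediate
10 | (E)-3-[4-(tert-butyldimethylsilyloxy)phenyl]prop-2-enoic acid | OC(=O)/C=C/c1ccc(O[Si](C)(C)C(C)(C)C)cc1 | intermediate
11 | 3-hydroxy-2,4-bis(3-methylbut-2-en-1-yl)phenyl (E)-3-[4-(tert-butyldimethylsilyloxy)phenyl]prop-2-enoate | CC(C)=CCc1ccc(OC(=O)/C=C/c2ccc(O[Si](C)(C)C(C)(C)C)cc2)c(CC=C(C)C)c1O | intermediate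
12 | caged radical pair: 3-hydroxy-2,4-diprenylphenoxyl radical plus (E)-4-(tert-butyldimethylsilyloxy)cinnamoyl radical | CC(C)=CCc1ccc([O])c(CC=C(C)C)c1O.O=[C]/C=C/c1ccc(O[Si](C)(C)C(C)(C)C)cc1 | intermediate
13 | 6-[(E)-4-(tert-butyldimethylsilyloxy)cinnamoyl]-3-hydroxy-2,4-bis(3-methylbut-2-en-1-yl)cyclohexa-2,4-dien-1-one (racemic, transient) | CC(C)=CCC1=CC(C(=O)/C=C/c2ccc(O[Si](C)(C)C(C)(C)C)cc2)C(=O)C(CC=C(C)C)=C1O | intermediate
14 | (E)-3-[4-(tert-butyldimethylsilyloxy)phenyl]-1-[2,4-dihydroxy-3,5-bis(3-methylbut-2-en-1-yl)phenyl]prop-2-en-1-one | CC(C)=CCc1cc(C(=O)/C=C/c2ccc(O[Si](C)(C)C(C)(C)C)cc2)c(O)c(CC=C(C)C)c1O | intermediate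
15 | (E)-1-[2,4-dihydroxy-3,5-bis(3-methylbut-2-en-1-yl)phenyl]-3-(4-hydroxyphenyl)prop-2-en-1-one | CC(C)=CCc1cc(C(=O)/C=C/c2ccc(O)cc2)c(O)c(CC=C(C)C)c1O | target

Total step count: 8. Longest linear sequence: 7 (steps 1, 2, 3, 4, 6, 7, 8).

**Steps most likely to fail**

Risk 1 (step 7).
- What may go wrong: the excited state may be drained by cinnamate E/Z isomerisation. The strongly absorbing chalcone may screen the light as it builds up. Radicals may escape from the cage, which regenerates the phenol. The free OH may add to a neighbouring prenyl double bond under light, and over-irradiation may close the chalcone to the flavanone.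
- Fallback: it replaces the light-driven shift by a carbanion acylation. It sets out from 6 (with 10 as acyl source) and comes back to the route at 14.
- Acid 10 is condensed with MeNHOMe·HCl (EDC, Et3N, CH2Cl2) to the Weinreb amide (E)-3-[4-(tert-butyldimethylsilyloxy)phenyl]-N-methoxy-N-methylprop-2-enamide F1.
- Arene 6 is lithiated ortho to its less hindered acetal oxygen (s-BuLi, TMEDA, THF, −78 °C) to [2,4-bis(methoxymethoxy)-3,5-bis(3-methylbut-2-en-1-yl)phenyl]lithium F2.
- F2 adds 1,2 to F1 and, after an aqueous quench, should give the fully protected chalcone (E)-1-[2,4-bis(methoxymethoxy)-3,5-bis(3-methylbut-2-en-1-yl)phenyl]-3-[4-(tert-butyldimethylsilyloxy)phenyl]prop-2-en-1-one F3.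
- Brief treatment with catalytic HCl in MeOH removes the two acetals and gives 14. The aryl silyl ether is the more acid-resistant group, and its loss would only anticipate step 8.

Risk 2 (step 4).
- What may go wrong: acid may protonate a prenyl double bond so that the neighbouring OH closes a chroman. The liberated formaldehyde equivalent may also be captured by the very electron-rich free ring position.
- Fallback: it reaches the diol without acetals and without acid. It sets out from 1 and comes back to the route at 7.
- Tsuji–Trost-type O-tert-prenylation of 1 (tert-butyl 2-methylbut-3-en-2-yl carbonate, Pd(PPh3)4 cat., THF, 0 °C) gives 1-bromo-2,4-bis[(2-methylbut-3-en-2-yl)oxy]benzene F4.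
- Heating F4 (N,N-diethylaniline, about 130 °C) triggers two aromatic Claisen rearrangements. Bromine blocks the third activated ring position, so both groups should end on the two remaining ortho carbons to give 4-bromo-2,6-bis(3-methylbut-2-en-1-yl)benzene-1,3-diol F5.
- n-BuLi (3.3 equiv, THF, −78 °C) deprotonates both OH groups and exchanges the bromine to give the trilithiated species dilithium 4-lithio-2,6-bis(3-methylbut-2-en-1-yl)benzene-1,3-diolate F6. Quenching F6 with water gives 7.

Risk 3 (step 3).
- What may go wrong: deprotonation of the benzylic/allylic CH2 of the first prenyl group may compete, with subsequent double-bond migration. The hindered aryl-metal species may also attack prenyl bromide in the SN2' sense.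
- Fallback: it fixes both prenylation sites by halogens before any prenyl group is present. It sets out from 1 and comes back to the route at 6.
- Iodination of 1 between the two hydroxyls (I2, NaHCO3, water, 0 °C, the conditions that take resorcinol to its 2-iodide) gives 4-bromo-2-iodobenzene-1,3-diol F7.
- MOM protection as in step 1 gives 1-bromo-3-iodo-2,4-bis(methoxymethoxy)benzene F8.
- A double, ligand-controlled linear-selective Suzuki–Miyaura coupling of F8 with prenylboronic acid pinacol ester (Pd catalyst, K3PO4, THF/H2O, 40–70 °C) replaces both halogens by prenyl groups and gives 6.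

**Further compounds**
F1 | step 7 | (E)-3-[4-(tert-butyldimethylsilyloxy)phenyl]-N-methoxy-N-methylprop-2-enamide | CON(C)C(=O)/C=C/c1ccc(O[Si](C)(C)C(C)(C)C)cc1
F2 | step 7 | [2,4-bis(methoxymethoxy)-3,5-bis(3-methylbut-2-en-1-yl)phenyl]lithium | CC(C)=CCc1cc([Li])c(OCOC)c(CC=C(C)C)c1OCOC
F3 | step 7 | (E)-1-[2,4-bis(methoxymethoxy)-3,5-bis(3-methylbut-2-en-1-yl)phenyl]-3-[4-(tert-butyldimethylsilyloxy)phenyl]prop-2-en-1-one | CC(C)=CCc1cc(C(=O)/C=C/c2ccc(O[Si](C)(C)C(C)(C)C)cc2)c(OCOC)c(CC=C(C)C)c1OCOC
F4 | step 4 | 1-bromo-2,4-bis[(2-methylbut-3-en-2-yl)oxy]benzene | C=CC(C)(C)Oc1ccc(Br)c(OC(C)(C)C=C)c1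
F5 | step 4 | 4-bromo-2,6-bis(3-methylbut-2-en-1-yl)benzene-1,3-diol | CC(C)=CCc1cc(Br)c(O)c(CC=C(C)C)c1O
F6 | step 4 | dilithium 4-lithio-2,6-bis(3-methylbut-2-en-1-yl)benzene-1,3-diolate | [Li]c1cc(CC=C(C)C)c(O[Li])c(CC=C(C)C)c1O[Li]
F7 | step 3 | 4-bromo-2-iodobenzene-1,3-diol | Oc1ccc(Br)c(O)c1I
F8 | step 3 | 1-bromo-3-iodo-2,4-bis(methoxymethoxy)benzene | COCOc1ccc(Br)c(OCOC)c1I
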